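**Analysis of the target**

Compound 19 is a 2,3-dihydrobenzofuran: a benzene ring fused to a five-membered cyclic ether made of O1, C2, C3, C3a and C7a, in which C3 is an unsubstituted benzylic CH2. C5, para to O1, carries an (E)-acrylic acid. C2 carries the branch C1'(H)(CH3)–C2'H2–O, whose oxygen is esterified with (E)-4-hydroxycinnamic acid. The two stereocenters, C2 in the ring and C1' beside it, are both S. They are neighbours, but the bond between them rotates freely, so no ring relays one to the other and each must be controlled separately. The sensitive groups are two aryl-conjugated E alkenes (acceptors for carbenes and radicals), a free phenol, a free carboxylic acid and an alkyl cinnamate ester that strong base would cleave. The difficulty is that C2 is an ether carbon flanked by a bare CH2 and a methyl-bearing stereocenter, so the target keeps no carbonyl group or alkene from which the C2–C3 bond or the C2 configuration could obviously be derived. The plan rests on the chain O1–C2–C1'(CH3)–C2'–O, which has the skeleton of hydroxy ester 1 with C1' already correctly configured. Once that chain hangs on the arene through O1, C2 is an oxygen-activated CH2 five atoms from the benzylic carbon C3, the right distance for a carbene on C3 to insert into a C2–H bond.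

**Retrosynthetic reasoning**

19 to 18. The acrylic acid is carried as its tert-butyl ester, so it cannot compete when the C2' alcohol is acylated. The last step only liberates it, by acid, which leaves the cinnamate ester and both alkenes alone.

18 to 16 and 17. The C2'–O acyl bond is cut next. The coumaroyl unit brings a phenol and an electron-rich alkene that would not survive the carbene, radical or palladium steps, so it is attached as late as possible. The forward reaction must esterify a primary alcohol with the carboxyl group of 17 and leave its phenol untouched.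

16 to 15, then to 13 and 14. After silyl removal, the C5–vinyl bond is cut as a Heck disconnection. The acrylate is a carbene acceptor and cannot be present earlier, so a bromine at C5 holds its place from starting material 4 onwards.

13 to 11 (through 12), then to 10. A carbene at C3 needs an acceptor group, and the target has none there, so the C3 carboxyl group must be removed without trace. Radical decarboxylation through thiohydroxamate ester 12 replaces CO2H by H at a benzylic carbon without base, so C2 is not at risk. The ester of 10 is the trichloroethyl ester from alcohol 7 because it is cleaved reductively at neutral pH. A basic hydrolysis would form a C3 enolate that can expel O1 from C2, open the ring and erase the C2 stereocenter.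

10 to 9. The C2–C3 bond is cut here. This removes the ring and the C2 stereocenter in one move and leads back to an open aryl ether whose only stereocenter is C1'. Cutting O1–C2 or C3–C3a would leave the C2 configuration to be made on an acyclic chain by separate means.

9 to 8, then to 6 and 7, then to 5. The diazo group comes from diazo transfer onto the doubly activated CH2 of 8. Ester 8 is made from acid 6 and alcohol 7, and 6 comes from methyl ester 5. The ether is built on the methyl ester and the ester is exchanged afterwards. A trichloroethyl ester beside a free phenoxide is an activated ester set up to close to the five-membered lactone, and the free hydroxy acid would lactonise on any attempt to activate it.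

5 to 3 and 4. The aryl O–CH2 bond, the future O1–C2 bond, is cut as a Mitsunobu etherification at a primary carbon, which does not touch C1'.

3 to 2, then to 1. Silylation of the hydroxyl group of 1 and reduction of its ester give 3. The ester carbon of 1 becomes C2 and the carbinol carbon becomes C2'.

**Alternatives that were turned down**

Alternative 1: This route cuts C2–C1' and C3–C3a at once and leaves the O1–C7a bond for later.
- Forward step: secondary boronate A2 and vinyllithium A4 form a vinyl boron ate complex. With aryl triflate A3 under Pd(OAc)2 and the diphosphine MandyPhos, the arylpalladium species triggers a 1,2-shift. C1' moves from boron to C2 with retention and the aryl group bonds to C3, giving boronate A1.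
- For it: it is convergent, and C2 is set by the catalyst independently of C1'. C3 is born as CH2, so no ester has to be removed afterwards. On that point it is stronger than the chosen plan.
- Against it: the migrating group is an alpha-branched secondary alkyl group, the least willing kind in such shifts. A2 has to be made enantioenriched by a separate asymmetric step, since no chiral-pool compound maps onto it as directly as 1 maps onto the chosen precursor. After the coupling come C–B oxidation, an intramolecular etherification of an unactivated aryl chloride by a secondary alcohol, and a bromination to give C5 a handle.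
- Comparison: the uncertainty is spread over three operations rather than one. The chosen plan offers a precursor made by routine reactions, with ring and C2 formed together and the C5 bromide in place from the start.

Alternative 2: This route makes C1' by adding H to an alkene and puts the C2' oxygen in through silicon. The ring is again closed later at O1–C7a.
- Forward step: dimethylsilyl ether A6 of an (S)-allylic alcohol undergoes platinum-catalysed (H2PtCl6) 5-endo intramolecular hydrosilylation of its 1,1-disubstituted alkene. This gives oxasilacyclopentane A5, in which C1' is set relative to C2 by the short tether.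
- For it: the key step is cheap and tolerant, and it is more reliable than a carbene insertion. C1' needs no chiral-pool source.
- Against it: the absolute configuration is only moved back one step, because the allylic alcohol must first be made enantioenriched. Oxidative cleavage of C–Si then leaves a primary and a secondary hydroxyl group to be told apart. The ring closure consumes the aryl bromide, so C5 again needs a late halogenation.
- Comparison: the step count is clearly higher. The chosen plan offers C1' at no cost and a halogen that survives to the Heck step.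

Alternative 3: This route cuts C3a–C3 and O1–C2 together.
- Forward step: zerovalent palladium with a chiral phosphine inserts into the C–I bond of iodophenol A8. The aryl group adds to the unsubstituted vinyl end of isoprene A9, and the phenoxide closes on the resulting allyl complex at C2, giving dihydrobenzofuran A7.
- For it: one step from two commodity chemicals delivers the ring, C2 and the C5 bromide. In step economy it is much stronger than the chosen plan, probably by half the step count.
- Against it: the step needs three selectivities at once (which alkene inserts, where the phenoxide attacks, and which face). C1' must then be made by hydroboration of a 1,1-disubstituted alkene whose faces differ only through the neighbouring C2, a case where both substrate and reagent control are weak. The C1' epimers differ by one methyl group on a rotating chain and would be hard to separate.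
- Comparison: the chosen plan is longer but takes C1' from the chiral pool and leaves a single stereochemical question, C2, to one catalyst-controlled step.

Key step: step 7

Assumption: Rh2(R-PTTL)4 is taken to have the sense of induction at the ether CH2 that leads to 10; if the substrate shows the opposite sense, the mirror-image catalyst Rh2(S-PTTL)4 takes its place and nothing else changes.

**Route**

Step 1
Reactants: 1 methyl (S)-3-hydroxy-2-methylpropanoate
Product: 2 methyl (S)-3-[(tert-butyldimethylsilyl)oxy]-2-methylpropanoate
Conditions: TBSCl, imidazole, DMF, 0 °C → rt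
Reagents that add atoms: tert-butyldimethylsilyl chloride, CC(C)(C)[Si](C)(C)Cl
Why: Silylation of a primary alcohol under imidazole catalysis; the stereocenter is not involved and the mild base does not enolise the ester.

Step 2
Reactants: 2 methyl (S)-3-[(tert-butyldimethylsilyl)oxy]-2-methylpropanoate
Product: 3 (R)-3-[(tert-butyldimethylsilyl)oxy]-2-methylpropan-1-ol
Conditions: i-Bu2AlH (2.3 equiv), CH2Cl2, −78 → 0 °C; aq. potassium sodium tartrate
Reagents that add atoms: none
Why: Hydride reduction of the ester to the primary alcohol; the aldehyde stage is reduced faster than it can enolise, so the center is kept (its descriptor changes to R only because the priorities change).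

Step 3
Reactants: 3 (R)-3-[(tert-butyldimethylsilyl)oxy]-2-methylpropan-1-ol; 4 methyl 2-(5-bromo-2-hydroxyphenyl)acetate
Product: 5 methyl 2-{5-bromo-2-[(R)-3-(tert-butyldimethylsilyloxy)-2-methylpropoxy]phenyl}acetate
Conditions: PPh3, DIAD, THF, 0 °C → rt
Reagents that add atoms: none
Why: Mitsunobu etherification of a phenol with a primary alcohol; the substitution takes place at CH2, so C1' is untouched, and the methyl ester is too poor an acylating agent to lactonise onto the phenoxide.

Step 4
Reactants: 5 methyl 2-{5-bromo-2-[(R)-3-(tert-butyldimethylsilyloxy)-2-methylpropoxy]phenyl}acetate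
Product: 6 2-{5-bromo-2-[(R)-3-(tert-butyldimethylsilyloxy)-2-methylpropoxy]phenyl}acetic acid
Conditions: LiOH·H2O, THF/MeOH/H2O, rt; then 0.5 M HCl to pH 4, 0 °C
Reagents that add atoms: lithium hydroxide, [Li+].[OH-]
Why: Saponification of an unhindered methyl ester; the aryl ether, the aryl bromide and the primary silyl ether are stable to cold aqueous hydroxide and to a brief pH 4 work-up.

Step 5
Reactants: 6 2-{5-bromo-2-[(R)-3-(tert-butyldimethylsilyloxy)-2-methylpropoxy]phenyl}acetic acid; 7 2,2,2-trichloroethanol
Product: 8 2,2,2-trichloroethyl 2-{5-bromo-2-[(R)-3-(tert-butyldimethylsilyloxy)-2-methylpropoxy]phenyl}acetate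
Conditions: DCC, DMAP (cat.), CH2Cl2, 0 °C → rt
Reagents that add atoms: none
Why: Steglich esterification; with the phenol already alkylated there is no internal nucleophile, so the activated acid can only meet alcohol 7.

Step 6
Reactants: 8 2,2,2-trichloroethyl 2-{5-bromo-2-[(R)-3-(tert-butyldimethylsilyloxy)-2-methylpropoxy]phenyl}acetate
Product: 9 2,2,2-trichloroethyl 2-{5-bromo-2-[(R)-3-(tert-butyldimethylsilyloxy)-2-methylpropoxy]phenyl}-2-diazoacetate
Conditions: 2-nitrobenzenesulfonyl azide, DBU, MeCN, 0 °C
Reagents that add atoms: 2-nitrobenzenesulfonyl azide, [N-]=[N+]=NS(=O)(=O)c1ccccc1[N+](=O)[O-]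
Why: Regitz diazo transfer onto the CH2 activated by both aryl and ester; the electron-poor sulfonyl azide is chosen because the ortho-alkoxy group lowers the acidity of the methylene.

Step 7
Reactants: 9 2,2,2-trichloroethyl 2-{5-bromo-2-[(R)-3-(tert-butyldimethylsilyloxy)-2-methylpropoxy]phenyl}-2-diazoacetate
Product: 10 2,2,2-trichloroethyl (2R,3R)-5-bromo-2-[(S)-1-(tert-butyldimethylsilyloxy)propan-2-yl]-2,3-dihydrobenzofuran-3-carboxylate (2,3-cis)
Conditions: Rh2(R-PTTL)4 (1 mol%), toluene, 4 Å MS, −60 → −20 °C, slow addition of 9
Reagents that add atoms: none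
Why: Rh2(R-PTTL)4 takes N2 from 9 and forms a rhodium-bound donor/acceptor carbene at the future C3, which inserts into one C–H bond of the aryl ether CH2 through a concerted but asynchronous three-centre transition state with hydride-like character at carbon. The closest known reaction type is the enantioselective intramolecular C–H insertion of ortho-alkoxy aryldiazoacetates under chiral dirhodium tetracarboxylates, which gives cis-2-substituted 2,3-dihydrobenzofuran-3-carboxylates. The dihydrofuran ring closes by a 1,5-insertion: the carbene carbon bonds to the carbon five atoms away, forming C2–C3 and a five-membered ring. C2 is set by which of the two diastereotopic ether hydrogens the chiral carboxylate ligands let the carbene reach, that is by the catalyst, with the neighbouring C1' center as a weaker bias that has to be matched. C3 is set relative to C2 by the usual preference of this insertion for the ester and the C2 substituent on the same face; it is erased in step 9, so its outcome does not matter. Site selectivity is needed against the tertiary C1'–H (six-membered ring) and the CH2 beside the silyl ether (seven-membered ring), and is secured by the lone pair of O1, which stabilises the positive charge building on C2, and by the kinetic preference for the five-membered ring. The aryl bromide, the silyl ether and the electron-poor trichloroethyl group offer the electrophilic carbene nothing to react with, and slow addition at low temperature keeps carbene dimerisation down.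

Step 8
Reactants: 10 2,2,2-trichloroethyl (2R,3R)-5-bromo-2-[(S)-1-(tert-butyldimethylsilyloxy)propan-2-yl]-2,3-dihydrobenzofuran-3-carboxylate
Product: 11 (2R,3R)-5-bromo-2-[(S)-1-(tert-butyldimethylsilyloxy)propan-2-yl]-2,3-dihydrobenzofuran-3-carboxylic acid
Conditions: Zn dust, THF/1 M aq. KH2PO4, rt
Reagents that add atoms: none
Why: Reductive fragmentation of the trichloroethyl ester (zinc insertion into C–Cl, then beta-elimination of the carboxylate); the medium is near neutral, so no C3 enolate forms and the ring cannot open, and the aryl bromide and silyl ether are not reduced by zinc.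

Step 9
Reactants: 11 (2R,3R)-5-bromo-2-[(S)-1-(tert-butyldimethylsilyloxy)propan-2-yl]-2,3-dihydrobenzofuran-3-carboxylic acid
Product: 13 (S)-5-bromo-2-[(S)-1-(tert-butyldimethylsilyloxy)propan-2-yl]-2,3-dihydrobenzofuran, via Barton ester 12 (not isolated)
Conditions: 2-mercaptopyridine N-oxide, DCC, DMAP (cat.), CH2Cl2, 0 °C → rt, dark; then t-BuSH (excess), hν (tungsten lamp), rt
Reagents that add atoms: none
Why: Barton reductive decarboxylation: the thiohydroxamate ester fragments under light to CO2 and a benzylic C3 radical, which takes hydrogen from the thiol in a chain; thiyl radicals do not attack the aryl bromide. C2 is not a radical site, and opening of the C2–O1 bond from the C3 radical is disfavoured because that bond lies in the ring plane, orthogonal to the benzylic radical orbital, so C2 is kept (now S by the priority change).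

Step 10
Reactants: 13 (S)-5-bromo-2-[(S)-1-(tert-butyldimethylsilyloxy)propan-2-yl]-2,3-dihydrobenzofuran; 14 tert-butyl acrylate
Product: 15 tert-butyl (E)-3-{(S)-2-[(S)-1-(tert-butyldimethylsilyloxy)propan-2-yl]-2,3-dihydrobenzofuran-5-yl}acrylate
Conditions: Pd(OAc)2, P(o-tol)3, Et3N, DMF, 100 °C
Reagents that add atoms: none
Why: Heck reaction of an aryl bromide with an acrylate; syn insertion and syn beta-hydride elimination give the E alkene, and neither stereocenter is near the reacting site.

Step 11
Reactants: 15 tert-butyl (E)-3-{(S)-2-[(S)-1-(tert-butyldimethylsilyloxy)propan-2-yl]-2,3-dihydrobenzofuran-5-yl}acrylate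
Product: 16 tert-butyl (E)-3-{(S)-2-[(S)-1-hydroxypropan-2-yl]-2,3-dihydrobenzofuran-5-yl}acrylate
Conditions: TBAF, THF, 0 °C → rt; aq. NH4Cl
Reagents that add atoms: none
Why: Fluoride cleavage of the primary silyl ether; the hindered tert-butyl ester is not attacked.

Step 12
Reactants: 16 tert-butyl (E)-3-{(S)-2-[(S)-1-hydroxypropan-2-yl]-2,3-dihydrobenzofuran-5-yl}acrylate; 17 (E)-3-(4-hydroxyphenyl)acrylic acid
Product: 18 (S)-2-{(S)-5-[(E)-3-tert-butoxy-3-oxoprop-1-en-1-yl]-2,3-dihydrobenzofuran-2-yl}propyl (E)-3-(4-hydroxyphenyl)acrylate
Conditions: 17 (1.3 equiv), PPh3, DIAD (added last), THF, 0 °C → rt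
Reagents that add atoms: none
Why: Mitsunobu esterification; the carboxylic acid of 17 is several pKa units more acidic than its phenol, so it alone is deprotonated by the betaine and attacks the activated primary alcohol, a known chemoselective way to esterify unprotected phenolic acids. The reacting carbon is C2', so C1' is unaffected.

Step 13
Reactants: 18 (S)-2-{(S)-5-[(E)-3-tert-butoxy-3-oxoprop-1-en-1-yl]-2,3-dihydrobenzofuran-2-yl}propyl (E)-3-(4-hydroxyphenyl)acrylate
Product: 19 (E)-3-{(S)-2-[(S)-1-{[(E)-3-(4-hydroxyphenyl)acryloyl]oxy}propan-2-yl]-2,3-dihydrobenzofuran-5-yl}acrylic acid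
Conditions: TFA/CH2Cl2 (1:4), 0 °C → rt
Reagents that add atoms: none
Why: Acidolysis of the tert-butyl ester by alkyl–oxygen cleavage with loss of isobutene; the primary alkyl cinnamate, the cyclic ether and both E alkenes are stable to anhydrous acid.

**Compound list**

1 | methyl (S)-3-hydroxy-2-methylpropanoate | C[C@@H](CO)C(=O)OC | starting material
2 | methyl (S)-3-[(tert-butyldimethylsilyl)oxy]-2-methylpropanoate | C[C@@H](CO[Si](C)(C)C(C)(C)C)C(=O)OC | intermediate
3 | (R)-3-[(tert-butyldimethylsilyl)oxy]-2-methylpropan-1-ol | C[C@@H](CO[Si](C)(C)C(C)(C)C)CO | intermediate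
4 | methyl 2-(5-bromo-2-hydroxyphenyl)acetate | COC(=O)Cc1cc(Br)ccc1O | starting material
5 | methyl 2-{5-bromo-2-[(R)-3-(tert-butyldimethylsilyloxy)-2-methylpropoxy]phenyl}acetate | C[C@@H](CO[Si](C)(C)C(C)(C)C)COc1ccc(Br)cc1CC(=O)OC | intermediate
6 | 2-{5-bromo-2-[(R)-3-(tert-butyldimethylsilyloxy)-2-methylpropoxy]phenyl}acetic acid | C[C@@H](CO[Si](C)(C)C(C)(C)C)COc1ccc(Br)cc1CC(=O)O | intermediate
7 | 2,2,2-trichloroethanol | OCC(Cl)(Cl)Cl | starting material
8 | 2,2,2-trichloroethyl 2-{5-bromo-2-[(R)-3-(tert-butyldimethylsilyloxy)-2-methylpropoxy]phenyl}acetate | C[C@@H](CO[Si](C)(C)C(C)(C)C)COc1ccc(Br)cc1CC(=O)OCC(Cl)(Cl)Cl | intermediate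
9 | 2,2,2-trichloroethyl 2-{5-bromo-2-[(R)-3-(tert-butyldimethylsilyloxy)-2-methylpropoxy]phenyl}-2-diazoacetate | C[C@@H](CO[Si](C)(C)C(C)(C)C)COc1ccc(Br)cc1C(=[N+]=[N-])C(=O)OCC(Cl)(Cl)Cl | intermediate
10 | 2,2,2-trichloroethyl (2R,3R)-5-bromo-2-[(S)-1-(tert-butyldimethylsilyloxy)propan-2-yl]-2,3-dihydrobenzofuran-3-carboxylate (2,3-cis) | C[C@@H](CO[Si](C)(C)C(C)(C)C)[C@@H]1[C@H](C(=O)OCC(Cl)(Cl)Cl)c2cc(Br)ccc2O1 | intermediate
11 | (2R,3R)-5-bromo-2-[(S)-1-(tert-butyldimethylsilyloxy)propan-2-yl]-2,3-dihydrobenzofuran-3-carboxylic acid | C[C@@H](CO[Si](C)(C)C(C)(C)C)[C@@H]1[C@H](C(=O)O)c2cc(Br)ccc2O1 | intermediate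
12 | 2-thioxopyridin-1(2H)-yl (2R,3R)-5-bromo-2-[(S)-1-(tert-butyldimethylsilyloxy)propan-2-yl]-2,3-dihydrobenzofuran-3-carboxylate | C[C@@H](CO[Si](C)(C)C(C)(C)C)[C@@H]1[C@H](C(=O)On3ccccc3=S)c2cc(Br)ccc2O1 | intermediate
13 | (S)-5-bromo-2-[(S)-1-(tert-butyldimethylsilyloxy)propan-2-yl]-2,3-dihydrobenzofuran | C[C@@H](CO[Si](C)(C)C(C)(C)C)[C@@H]1Cc2cc(Br)ccc2O1 | intermediate
14 | tert-butyl acrylate | C=CC(=O)OC(C)(C)C | starting material
15 | tert-butyl (E)-3-{(S)-2-[(S)-1-(tert-butyldimethylsilyloxy)propan-2-yl]-2,3-dihydrobenzofuran-5-yl}acrylate | C[C@@H](CO[Si](C)(C)C(C)(C)C)[C@@H]1Cc2cc(/C=C/C(=O)OC(C)(C)C)ccc2O1 | intermediate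
16 | tert-butyl (E)-3-{(S)-2-[(S)-1-hydroxypropan-2-yl]-2,3-dihydrobenzofuran-5-yl}acrylate | C[C@@H](CO)[C@@H]1Cc2cc(/C=C/C(=O)OC(C)(C)C)ccc2O1 | intermediate
17 | (E)-3-(4-hydroxyphenyl)acrylic acid | OC(=O)/C=C/c1ccc(O)cc1 | starting material
18 | (S)-2-{(S)-5-[(E)-3-tert-butoxy-3-oxoprop-1-en-1-yl]-2,3-dihydrobenzofuran-2-yl}propyl (E)-3-(4-hydroxyphenyl)acrylate | C[C@@H](COC(=O)/C=C/c1ccc(O)cc1)[C@@H]1Cc2cc(/C=C/C(=O)OC(C)(C)C)ccc2O1 | intermediate
19 | (E)-3-{(S)-2-[(S)-1-{[(E)-3-(4-hydroxyphenyl)acryloyl]oxy}propan-2-yl]-2,3-dihydrobenzofuran-5-yl}acrylic acid | C[C@@H](COC(=O)/C=C/c1ccc(O)cc1)[C@@H]1Cc2cc(/C=C/C(=O)O)ccc2O1 | target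

**Step count and risk**

Total step count: 13. Longest linear sequence: 13 steps, from 1 to 19; compounds 4, 7, 14 and 17 enter as purchased materials.

Least certain steps:

Step 7 (key step). The likeliest failure is poor discrimination between the two diastereotopic ether hydrogens, if the catalyst and the C1' center work against each other. Lesser risks are insertion at the tertiary C1'–H or beside the silyl ether, and carbene dimerisation. The C3 outcome is irrelevant, since both C3 epimers converge in step 9. The fallback sets out from 3 and returns at 13, building the ring as an aromatic benzofuran and setting C2 by hydrogenation. Alcohol 3 is oxidised under Swern conditions to (S)-3-[(tert-butyldimethylsilyl)oxy]-2-methylpropanal F1. Ohira–Bestmann homologation (dimethyl (1-diazo-2-oxopropyl)phosphonate, K2CO3, MeOH) converts F1 into (R)-tert-butyldimethyl[(2-methylbut-3-yn-1-yl)oxy]silane F2. Sonogashira coupling of F2 at the C–I bond of 4-bromo-2-iodophenol A8 (Pd(PPh3)2Cl2, CuI, Et3N), with cyclisation of the phenol onto the alkyne in the same flask, gives 5-bromo-2-[(S)-1-(tert-butyldimethylsilyloxy)propan-2-yl]benzofuran F3. Asymmetric hydrogenation of the furan C2=C3 bond (Ru(cod)(2-methylallyl)2 with a chiral N-heterocyclic carbene ligand, H2) should then give 13 with C2 set by the catalyst.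

Step 9. The stabilised benzylic radical abstracts hydrogen slowly, so recombination with the pyridylthio group or premature collapse of the light-sensitive ester can compete with reduction. The fallback sets out from 11 and returns at 13. Acid 11 is coupled with N-hydroxyphthalimide (N,N'-diisopropylcarbodiimide, DMAP) to give 1,3-dioxoisoindolin-2-yl (2R,3R)-5-bromo-2-[(S)-1-(tert-butyldimethylsilyloxy)propan-2-yl]-2,3-dihydrobenzofuran-3-carboxylate F4. Single-electron reduction under visible light (Ru(bpy)3Cl2, a 1,4-dihydropyridine as reductant, t-BuSH as hydrogen donor) fragments F4 to the same C3 radical, with no sulfur group in the flask to trap it, and should give 13.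

Step 12. The phenol of 17 may be alkylated alongside the carboxylate, and the hydroxy acid may oligomerise once the alcohol is consumed. The fallback sets out from 16 and returns at 18 with a protected acid. Alcohol 16 is esterified with commercial (E)-4-acetoxycinnamic acid (EDC·HCl, DMAP, CH2Cl2) to give (S)-2-{(S)-5-[(E)-3-tert-butoxy-3-oxoprop-1-en-1-yl]-2,3-dihydrobenzofuran-2-yl}propyl (E)-3-(4-acetoxyphenyl)acrylate F5. The aryl acetate is far more electrophilic than the two conjugated alkyl esters, so aminolysis with pyrrolidine at 0 °C should remove it selectively and give 18.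

Step 13. The tert-butyl cation released may alkylate the phenol ring or the alkoxy-substituted benzofuran ring before it loses a proton. The fallback sets out from 13 and returns at 19, and never protects the acid. Bromide 13 is desilylated with TBAF to (S)-2-[(S)-5-bromo-2,3-dihydrobenzofuran-2-yl]propan-1-ol F6. F6 is esterified with 17 as in step 12 to give (S)-2-[(S)-5-bromo-2,3-dihydrobenzofuran-2-yl]propyl (E)-3-(4-hydroxyphenyl)acrylate F7. A Heck reaction of F7 with acrylic acid itself (Pd(OAc)2, P(o-tol)3, Et3N, DMF, 100 °C) should then give 19 directly; the monosubstituted acrylic acid inserts much faster than the beta-substituted cinnamate alkene already present.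

**Further compounds**

F1 | step 7 | (S)-3-[(tert-butyldimethylsilyl)oxy]-2-methylpropanal | C[C@@H](CO[Si](C)(C)C(C)(C)C)C=O
F2 | step 7 | (R)-tert-butyldimethyl[(2-methylbut-3-yn-1-yl)oxy]silane | C[C@@H](CO[Si](C)(C)C(C)(C)C)C#C
F3 | step 7 | 5-bromo-2-[(S)-1-(tert-butyldimethylsilyloxy)propan-2-yl]benzofuran | C[C@@H](CO[Si](C)(C)C(C)(C)C)c1cc2cc(Br)ccc2o1
F4 | step 9 | 1,3-dioxoisoindolin-2-yl (2R,3R)-5-bromo-2-[(S)-1-(tert-butyldimethylsilyloxy)propan-2-yl]-2,3-dihydrobenzofuran-3-carboxylate | C[C@@H](CO[Si](C)(C)C(C)(C)C)[C@@H]1[C@H](C(=O)ON3C(=O)c4ccccc4C3=O)c2cc(Br)ccc2O1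
F5 | step 12 | (S)-2-{(S)-5-[(E)-3-tert-butoxy-3-oxoprop-1-en-1-yl]-2,3-dihydrobenzofuran-2-yl}propyl (E)-3-(4-acetoxyphenyl)acrylate | C[C@@H](COC(=O)/C=C/c1ccc(OC(C)=O)cc1)[C@@H]1Cc2cc(/C=C/C(=O)OC(C)(C)C)ccc2O1
F6 | step 13 | (S)-2-[(S)-5-bromo-2,3-dihydrobenzofuran-2-yl]propan-1-ol | C[C@@H](CO)[C@@H]1Cc2cc(Br)ccc2O1
F7 | step 13 | (S)-2-[(S)-5-bromo-2,3-dihydrobenzofuran-2-yl]propyl (E)-3-(4-hydroxyphenyl)acrylate | C[C@@H](COC(=O)/C=C/c1ccc(O)cc1)[C@@H]1Cc2cc(Br)ccc2O1
A1 | alternative 1 | (2R,3S)-4-(2-chlorophenyl)-2-methyl-3-(4,4,5,5-tetramethyl-1,3,2-dioxaborolan-2-yl)butyl tert-butyldimethylsilyl ether | C[C@@H](CO[Si](C)(C)C(C)(C)C)[C@@H](B1OC(C)(C)C(C)(C)O1)Cc1ccccc1Cl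
A2 | alternative 1 | tert-butyldimethyl{[(S)-2-(4,4,5,5-tetramethyl-1,3,2-dioxaborolan-2-yl)propyl]oxy}silane | C[C@@H](CO[Si](C)(C)C(C)(C)C)B1OC(C)(C)C(C)(C)O1
A3 | alternative 1 | 2-chlorophenyl trifluoromethanesulfonate | O=S(=O)(Oc1ccccc1Cl)C(F)(F)F
A4 | alternative 1 | vinyllithium | [Li]C=C
A5 | alternative 2 | cis-5-(2-bromobenzyl)-2,2,4-trimethyl-1-oxa-2-silacyclopentane | C[C@H]1C[Si](C)(C)O[C@H]1Cc1ccccc1Br
A6 | alternative 2 | {[(S)-1-(2-bromophenyl)-3-methylbut-3-en-2-yl]oxy}dimethylsilane | C=C(C)[C@H](Cc1ccccc1Br)O[SiH](C)C
A7 | alternative 3 | (S)-5-bromo-2-(prop-1-en-2-yl)-2,3-dihydrobenzofuran | C=C(C)[C@@H]1Cc2cc(Br)ccc2O1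
A8 | alternative 3 | 4-bromo-2-iodophenol | Oc1ccc(Br)cc1I
A9 | alternative 3 | 2-methylbuta-1,3-diene (isoprene) | C=CC(C)=C
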